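The last bond made is C17–C18: C17 is the quaternary carbon shared by ring A (cyclopentene ester), ring C (cycloheptene) and ring D (piperidine). Lacking C18, ring A is a tautomeric cyclopentadiene ester whose C17 is nucleophilic. In the final step the N-methylamine on C20 (attached to C9) condenses with formaldehyde and the iminium ion is captured by C17: ring D closes, the quaternary stereocentre is set by the tether and the C12=C13–C14=C15 dienoate is left in place. The precursor is the finished carbocyclic A/B/C core with the spiro tetrahydropyran ketal (ring E), built by lactam-templated alkylation, metathesis, gold-catalysed Nazarov and Horner–Wadsworth–Emmons ring closures.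

Key step: step 21

Numbering (follows the target SMILES): C1–C2 ethyl, C3 hemiketal carbon, C4, C5, C6 spiro carbon, C7 (OCH2), O8, C9, C10, C11, C12=C13, C14=C15 (C15 bears CO2Me), C16, C17, C18, N19, C20, C21, C22. Ring A = C13–C17; ring B = C12/C13/C14/C21/C22; ring C = C6/C9–C13/C17; ring D = C6/C9/C20/N19/C18/C17; ring E = C3–C7/O8.

Assumption: the hemiketal carbon C3 epimerises through the open hydroxy ketone, and the configuration drawn is taken as the thermodynamic one; ketal intermediates are drawn with the same sense.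

Remark: the centres at C17 and at the phosphorus-bearing C15 in 27–33, the C12/C13 centres of 32, and the C17–H centre and ring-A diene tautomerism of 34/35 are of no consequence and are left undefined.

Step 1
Reactants: 1 (2E,6Z)-nona-2,6-dienal; 2 nitromethane
Product: 3 (3S,6Z)-3-(nitromethyl)non-6-enal
Conditions: (R)-α,α-diphenylprolinol trimethylsilyl ether (10 mol%), PhCO2H (10 mol%), MeOH, rt
Reagents that add atoms: none
Why: Iminium-catalysed Michael addition of nitromethane, in which the (R)-catalyst shields one face of the s-trans (E)-iminium ion so that the nitronate adds to the open β-face and should set the 3S centre (C9 of the target).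

Step 2
Reactants: 3 (3S,6Z)-3-(nitromethyl)non-6-enal
Product: 5 methyl (3S,6Z)-3-(nitromethyl)non-6-enoate, via carboxylic acid 4 (not isolated)
Conditions: NaClO2, NaH2PO4, 2-methylbut-2-ene, t-BuOH/H2O, 0 °C to rt; then TMSCHN2, PhMe/MeOH, 0 °C
Reagents that add atoms: sodium chlorite [Na+].[O-]Cl=O; (trimethylsilyl)diazomethane C[Si](C)(C)C=[N+]=[N-]
Why: Pinnick oxidation with an alkene scavenger spares the Z-alkene and the nitro group, and the neutral diazoalkane esterification should give the methyl ester needed for lactamisation.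

Step 3
Reactants: 5 methyl (3S,6Z)-3-(nitromethyl)non-6-enoate
Product: 7 (4S)-4-[(3Z)-hex-3-en-1-yl]pyrrolidin-2-one, via amino ester 6 (not isolated)
Conditions: Zn, AcOH, rt; then Et3N, MeOH, 50 °C
Reagents that add atoms: none
Why: Zinc reduces the aliphatic nitro group to the primary amine, which should close onto the methyl ester (5-exo-trig lactamisation) without touching C9 or the alkene.

Step 4
Reactants: 7 (4S)-4-[(3Z)-hex-3-en-1-yl]pyrrolidin-2-one
Product: 8 tert-butyl (4S)-4-[(3Z)-hex-3-en-1-yl]-2-oxopyrrolidine-1-carboxylate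
Conditions: Boc2O, DMAP (cat.), Et3N, CH2Cl2, rt
Reagents that add atoms: di-tert-butyl dicarbonate CC(C)(C)OC(=O)OC(=O)OC(C)(C)C
Why: N-acylation gives the imide-type N-Boc lactam, which is needed for clean enolate alkylation and for later opening at the carbonyl.

Step 5
Reactants: 8 N-Boc lactam; 9 3-bromo-1-(trimethylsilyl)prop-1-yne
Product: 10 3,4-trans-3-(silylpropynyl) N-Boc lactam
Conditions: LiHMDS, THF, −78 °C; then 9, −78 to −40 °C
Reagents that add atoms: none
Why: Enolate alkylation with a reactive propargylic bromide, entering trans to the C4 side chain (this centre is re-enolised in the next step).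

Step 6
Reactants: 10 3,4-trans-3-(silylpropynyl) N-Boc lactam; 11 formaldehyde
Product: 13 3-(TBSOCH2)-3-(silylpropynyl) N-Boc lactam (CH2OTBS trans and propynyl cis to hexenyl), via alcohol 12 (not isolated)
Conditions: LiHMDS, THF, −78 °C; monomeric CH2O (from cracked paraformaldehyde); then TBSOTf, −78 to 0 °C
Reagents that add atoms: tert-butyldimethylsilyl triflate CC(C)(C)[Si](C)(C)OS(=O)(=O)C(F)(F)F
Why: Aldol reaction of the trisubstituted lactam enolate with formaldehyde anti to the C4 hexenyl group should set the quaternary C6 with C7 trans and C17 cis to C10, and silylating the aldolate in the flask blocks retro-aldol and N-to-O Boc transfer.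

Step 7
Reactants: 13 3-(TBSOCH2)-3-(silylpropynyl) N-Boc lactam
Product: 14 N-Boc lactamol (2-hydroxypyrrolidine, epimers at C-2)
Conditions: LiBHEt3, THF, −78 °C
Reagents that add atoms: none
Why: Partial reduction of an N-acyl lactam, whose tetrahedral intermediate is stable at low temperature, should stop at the hemiaminal.

Step 8
Reactants: 14 N-Boc lactamol; 15 diethyl (2-oxobutyl)phosphonate
Product: 16 open-chain (E)-enone carbamate
Conditions: LiCl, i-Pr2NEt, MeCN, 40 °C
Reagents that add atoms: none
Why: The ring-opened aldehyde tautomer of the lactamol is trapped by a Horner–Wadsworth–Emmons reaction (LiCl/amine variant) to give the E-enone (C5=C4–C3) and free the C20–NHBoc arm.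

Step 9
Reactants: 16 open-chain (E)-enone carbamate
Product: 19 methyl ketal carbamate (ring E closed), via ethyl ketone 17 (not isolated), via hemiketal 18 (not isolated)
Conditions: [(Ph3P)CuH]6 (5 mol%), PhMe2SiH, toluene, rt; then CSA, MeOH, rt
Reagents that add atoms: methanol CO
Why: Copper hydride conjugate reduction is selective for the enone over the Z-alkene and the silylalkyne, and acidic methanol then removes the TBS group so that the C7 hydroxyl closes onto the C3 ketone (six-membered hemiketal) and is fixed as the anomerically favoured methyl ketal.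

Step 10
Reactants: 19 methyl ketal carbamate
Product: 20 N-methyl carbamate
Conditions: NaH, MeI, DMF, 0 °C
Reagents that add atoms: iodomethane CI
Why: Deprotonation and methylation of the carbamate N–H installs the N-methyl group while no other acidic site is present.

Step 11
Reactants: 20 N-methyl carbamate
Product: 22 methyl ketone (C17H2–C13(=O)–C12H3), via terminal alkyne 21 (not isolated)
Conditions: K2CO3, MeOH, rt; then Ph3PAuCl/AgSbF6 (2 mol%), MeOH/H2O (20:1), 60 °C
Reagents that add atoms: water O
Why: Protodesilylation followed by gold-catalysed Markovnikov hydration of the terminal alkyne should give the methyl ketone, with the cyclic methyl ketal persisting in methanol.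

Step 12
Reactants: 22 methyl ketone
Product: 23 2-(tert-butyldimethylsilyloxy)allyl compound
Conditions: LDA, THF, −78 °C; then TBSOTf
Reagents that add atoms: tert-butyldimethylsilyl triflate CC(C)(C)[Si](C)(C)OS(=O)(=O)C(F)(F)F
Why: Kinetic deprotonation occurs at the methyl group (the C17 methylene is neopentyl-hindered) and O-silylation gives the terminal silyl enol ether needed for metathesis.

Step 13
Reactants: 23 2-(tert-butyldimethylsilyloxy)allyl compound
Product: 24 cyclic silyl enol ether (ring C closed, C12=C13–OTBS)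
Conditions: second-generation Grubbs catalyst (5 mol%), toluene, 80 °C
Reagents that add atoms: none
Why: Ring-closing metathesis between the silyl enol ether alkene and the Z-hexenyl alkene should close the seven-membered ring C with loss of but-1-ene, the gem-disubstituted C6 favouring cyclisation.

Step 14
Reactants: 24 cyclic silyl enol ether
Product: 25 cyclohept-2-enone (C13=O, C11=C12)
Conditions: Pd(OAc)2 (1.1 equiv), MeCN, rt
Reagents that add atoms: none
Why: Saegusa–Ito oxidation of the regiodefined silyl enol ether gives the enone, which leaves C17 as the only α-position that can be enolised.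

Step 15
Reactants: 25 cyclohept-2-enone; 26 trimethyl 2-phosphonoacrylate
Product: 27 C17 Michael adduct (C17–CH2–CH(PO(OMe)2)CO2Me)
Conditions: LDA, THF, −78 °C; then 26, −78 °C; AcOH quench at −78 °C
Reagents that add atoms: none
Why: Kinetic α′-deprotonation at C17 and Michael addition to the vinylphosphonate gives a stabilised phosphonoacetate anion and forms the C17–C16 bond, the new centres being of no consequence.

Step 16
Reactants: 27 C17 Michael adduct
Product: 28 cycloheptanone (C13=O)
Conditions: H2 (1 atm), 10% Pd/C, EtOAc, rt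
Reagents that add atoms: none
Why: Heterogeneous hydrogenation removes the only C=C bond present, so that C12 becomes the less hindered enolisable position.

Step 17
Reactants: 28 cycloheptanone
Product: 29 vinyl triflate (C12=C13–OTf)
Conditions: KHMDS (2.2 equiv), THF, −78 °C; then PhNTf2
Reagents that add atoms: N-phenylbis(trifluoromethanesulfonimide) O=S(=O)(N(c1ccccc1)S(=O)(=O)C(F)(F)F)C(F)(F)F
Why: The first equivalent of base ionises the phosphonoacetate, the second removes a C12 proton rather than the hindered tertiary C17–H, and O-triflation of the kinetic enolate gives the C12=C13 enol triflate.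

Step 18
Reactants: 29 vinyl triflate; 30 prop-2-yn-1-yl acetate
Product: 31 enynyl acetate (C12=C13–C14≡C21–C22H2OAc)
Conditions: PdCl2(PPh3)2 (5 mol%), CuI (10 mol%), Et3N, THF, rt
Reagents that add atoms: none
Why: Sonogashira coupling of the vinyl triflate with the terminal alkyne forms the C13–C14 bond under mild basic conditions.

Step 19
Reactants: 31 enynyl acetate
Product: 33 ring-fusion cyclopentenone (ring B closed; C14=O, C12=C13), via cis-fused cyclopentenone 32 (not isolated)
Conditions: Ph3PAuCl/AgSbF6 (5 mol%), wet CH2Cl2, rt; then DBU, rt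
Reagents that add atoms: none
Why: Gold-catalysed 3,3-acyloxy shift of the propargylic acetate gives an acetoxy vinylallene that undergoes Nazarov-type 4π closure (C12–C22 bond) and hydrolysis to the cyclopentenone with its carbonyl on C14, and DBU then moves the double bond to the tetrasubstituted C12=C13 position.

Step 20
Reactants: 33 ring-fusion cyclopentenone
Product: 34 N-Boc aminomethyl dienoate methyl ketal (rings A, B, C and E; C17–H)
Conditions: LiCl, DBU, MeCN, rt to 60 °C
Reagents that add atoms: none
Why: Intramolecular Horner–Wadsworth–Emmons reaction of the phosphonoacetate carbanion (C15) with the C14 ketone closes the five-membered ring A and installs the tetrasubstituted C14=C15 ester alkene, the product equilibrating with its ring-A cyclopentadiene tautomers.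

Step 21
Reactants: 34 N-Boc aminomethyl dienoate methyl ketal; 11 formaldehyde
Product: 36 target compound CNP0192143.1, via amino hemiketal 35 (not isolated)
Conditions: TFA/CH2Cl2/H2O (9:9:2), rt; concentrate; then 37% aq. CH2O (1.5 equiv), TFA (2 equiv), MeCN/H2O, 60 °C; NaHCO3 work-up
Reagents that add atoms: water O
Why: Proposed new method: aqueous TFA removes the Boc group and hydrolyses the methyl ketal without opening ring E, and the secondary amine of 35 then condenses with formaldehyde to an N-methyl-N-methyleneiminium ion; ring A of 35 equilibrates by prototropy (through the C13 allyl cation or 1,5-hydrogen shifts) with cyclopentadiene tautomers in which C17 is an sp2 terminus of the ester-substituted diene, and this carbon should attack the iminium carbon to give a C13 allyl cation that loses H-12, leaving the C12=C13–C14=C15 dienoate directly (any cross-conjugated isomer should drain to it under the acid). The closest known reaction types are the Mannich aminomethylation of cyclopentadienes and the aza-Prins (iminium–ene) cyclisation of formaldiminium ions onto substituted alkenes, neither of which has been shown on a tetrasubstituted cyclopentadienyl ester with formation of a ring-fusion quaternary carbon. Ring D closes in a six-membered mode that is exo at the C13=C17 π bond and endo at the C=N bond, through a chair-like arrangement. The new stereocentre C17 is controlled by the tether: C20 sits on C9 on the face of ring C syn to C5, so the 1,3-bridge across C6 can only form cis and the azabicyclo[4.3.1]decane has one possible configuration. The step needs regioselectivity for C17 over C16 or C12 (both seven-membered alternatives), which the shorter six-membered closure and the reversibility of the Mannich addition should secure.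

Compound list
1 | (2E,6Z)-nona-2,6-dienal | CC/C=C\CC/C=C/C=O | starting material
2 | nitromethane | C[N+](=O)[O-] | starting material
3 | (3S,6Z)-3-(nitromethyl)non-6-enal | CC/C=C\CC[C@H](C[N+](=O)[O-])CC=O | intermediate
4 | (3S,6Z)-3-(nitromethyl)non-6-enoic acid | CC/C=C\CC[C@H](C[N+](=O)[O-])CC(=O)O | intermediate
5 | methyl (3S,6Z)-3-(nitromethyl)non-6-enoate | CC/C=C\CC[C@H](C[N+](=O)[O-])CC(=O)OC | intermediate
6 | methyl (3S,6Z)-3-(aminomethyl)non-6-enoate | CC/C=C\CC[C@H](CN)CC(=O)OC | intermediate
7 | (4S)-4-[(3Z)-hex-3-en-1-yl]pyrrolidin-2-one | O=C1C[C@H](CC/C=C\CC)CN1 | intermediate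
8 | tert-butyl (4S)-4-[(3Z)-hex-3-en-1-yl]-2-oxopyrrolidine-1-carboxylate | O=C1C[C@H](CC/C=C\CC)CN1C(=O)OC(C)(C)C | intermediate
9 | 3-bromo-1-(trimethylsilyl)prop-1-yne | C[Si](C)(C)C#CCBr | starting material
10 | tert-butyl 4-[(3Z)-hex-3-en-1-yl]-2-oxo-3-[3-(trimethylsilyl)prop-2-yn-1-yl]pyrrolidine-1-carboxylate, 3,4-trans, C4 as in 8 | O=C1[C@@H](CC#C[Si](C)(C)C)[C@H](CC/C=C\CC)CN1C(=O)OC(C)(C)C | intermediate
11 | formaldehyde | C=O | starting material
12 | 3-(hydroxymethyl) derivative of 10 with quaternary C3 (future C6): CH2OH trans and silylpropynyl cis to the hexenyl group | O=C1[C@@](CC#C[Si](C)(C)C)(CO)[C@H](CC/C=C\CC)CN1C(=O)OC(C)(C)C | intermediate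
13 | O-tert-butyldimethylsilyl ether of 12 | O=C1[C@@](CC#C[Si](C)(C)C)(CO[Si](C)(C)C(C)(C)C)[C@H](CC/C=C\CC)CN1C(=O)OC(C)(C)C | intermediate
14 | N-Boc lactamol: 2-hydroxypyrrolidine from 13 (lactam C=O reduced to CH–OH, epimers) | OC1[C@@](CC#C[Si](C)(C)C)(CO[Si](C)(C)C(C)(C)C)[C@H](CC/C=C\CC)CN1C(=O)OC(C)(C)C | intermediate
15 | diethyl (2-oxobutyl)phosphonate | CCC(=O)CP(=O)(OCC)OCC | starting material
16 | open-chain (E)-enone carbamate: C6 bears CH=CH–C(=O)Et, CH2OTBS, CH2C≡CSiMe3; C9 bears (3Z)-hex-3-enyl and CH2NHBoc | CCC(=O)/C=C/[C@@](CC#C[Si](C)(C)C)(CO[Si](C)(C)C(C)(C)C)[C@H](CC/C=C\CC)CNC(=O)OC(C)(C)C | intermediate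
17 | saturated ethyl ketone from 16 (C4–C5 single bond) | CCC(=O)CC[C@@](CC#C[Si](C)(C)C)(CO[Si](C)(C)C(C)(C)C)[C@H](CC/C=C\CC)CNC(=O)OC(C)(C)C | intermediate
18 | hemiketal: 2-ethyl-2-hydroxytetrahydropyran (ring E) with C6 bearing CH2C≡CSiMe3 and the C9 carbon (hexenyl, CH2NHBoc) | CC[C@@]1(O)CC[C@@](CC#C[Si](C)(C)C)(CO1)[C@H](CC/C=C\CC)CNC(=O)OC(C)(C)C | intermediate
19 | methyl ketal of 18 (2-ethyl-2-methoxytetrahydropyran, major anomer drawn) | CC[C@@]1(OC)CC[C@@](CC#C[Si](C)(C)C)(CO1)[C@H](CC/C=C\CC)CNC(=O)OC(C)(C)C | intermediate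
20 | N-methyl carbamate of 19 (CH2N(Me)Boc) | CC[C@@]1(OC)CC[C@@](CC#C[Si](C)(C)C)(CO1)[C@H](CC/C=C\CC)CN(C)C(=O)OC(C)(C)C | intermediate
21 | terminal alkyne from 20 (C6–CH2C≡CH) | CC[C@@]1(OC)CC[C@@](CC#C)(CO1)[C@H](CC/C=C\CC)CN(C)C(=O)OC(C)(C)C | intermediate
22 | methyl ketone (C6–CH2–C(=O)–CH3, i.e. C17, C13, C12) | CC[C@@]1(OC)CC[C@@](CC(C)=O)(CO1)[C@H](CC/C=C\CC)CN(C)C(=O)OC(C)(C)C | intermediate
23 | 2-(tert-butyldimethylsilyloxy)allyl compound (C6–CH2–C(OTBS)=CH2) | CC[C@@]1(OC)CC[C@@](CC(=C)O[Si](C)(C)C(C)(C)C)(CO1)[C@H](CC/C=C\CC)CN(C)C(=O)OC(C)(C)C | intermediate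
24 | spiro cyclic silyl enol ether: ring C (C6, C17H2, C13(OTBS)=C12H, C11H2, C10H2, C9) spiro to ring E at C6; CH2N(Me)Boc on C9 | CC[C@@]1(OC)CC[C@@]2(CC(O[Si](C)(C)C(C)(C)C)=CCC[C@@H]2CN(C)C(=O)OC(C)(C)C)CO1 | intermediate
25 | spiro cyclohept-2-enone: C13=O, C12=C11, C17H2 next to C6 | CC[C@@]1(OC)CC[C@@]2(CC(=O)C=CC[C@@H]2CN(C)C(=O)OC(C)(C)C)CO1 | intermediate
26 | trimethyl 2-phosphonoacrylate (methyl 2-(dimethoxyphosphoryl)prop-2-enoate) | C=C(C(=O)OC)P(=O)(OC)OC | starting material
27 | Michael adduct: 25 with CH2–CH(PO(OMe)2)CO2Me on C17 (epimers) | CC[C@@]1(OC)CC[C@@]2(C(CC(C(=O)OC)P(=O)(OC)OC)C(=O)C=CC[C@@H]2CN(C)C(=O)OC(C)(C)C)CO1 | intermediate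
28 | saturated cycloheptanone from 27 (C11–C12 single bond) | CC[C@@]1(OC)CC[C@@]2(C(CC(C(=O)OC)P(=O)(OC)OC)C(=O)CCC[C@@H]2CN(C)C(=O)OC(C)(C)C)CO1 | intermediate
29 | vinyl triflate: C13(OTf)=C12 in ring C | CC[C@@]1(OC)CC[C@@]2(C(CC(C(=O)OC)P(=O)(OC)OC)C(OS(=O)(=O)C(F)(F)F)=CCC[C@@H]2CN(C)C(=O)OC(C)(C)C)CO1 | intermediate
30 | prop-2-yn-1-yl acetate | C#CCOC(C)=O | starting material
31 | enynyl acetate: C13 bears C≡C–CH2OAc (C14, C21, C22), C12=C13 | CC[C@@]1(OC)CC[C@@]2(C(CC(C(=O)OC)P(=O)(OC)OC)C(C#CCOC(C)=O)=CCC[C@@H]2CN(C)C(=O)OC(C)(C)C)CO1 | intermediate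
32 | cis-fused cyclopentenone: ring B with C14=O, C21=C22, H on C12 and C13 | CC[C@@]1(OC)CC[C@@]2(C(CC(C(=O)OC)P(=O)(OC)OC)C3C(=O)C=CC3CC[C@@H]2CN(C)C(=O)OC(C)(C)C)CO1 | intermediate
33 | ring-fusion cyclopentenone: ring B with C14=O and C12=C13 shared with ring C; phosphonoacetate chain on C17 | CC[C@@]1(OC)CC[C@@]2(C(CC(C(=O)OC)P(=O)(OC)OC)C3=C(CCC3=O)CC[C@@H]2CN(C)C(=O)OC(C)(C)C)CO1 | intermediate
34 | tricyclic dienoate: rings A, B, C with C12=C13–C14=C15(CO2Me), C17–H, spiro methyl ketal ring E at C6, CH2N(Me)Boc on C9 | CC[C@@]1(OC)CC[C@@]2(CO1)[C@@H](CN(C)C(=O)OC(C)(C)C)CCC1=C3C(=C(C(=O)OC)CC32)CC1 | intermediate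
35 | amino hemiketal: 34 with CH2NHMe on C9 and the C3 hemiketal (OH) | CC[C@@]1(O)CC[C@@]2(CO1)[C@@H](CNC)CCC1=C3C(=C(C(=O)OC)CC32)CC1 | intermediate
36 | CNP0192143.1 | CC[C@@]1(O)CC[C@@]2(CO1)[C@@H]1CCC3=C4C(=C(C(=O)OC)C[C@@]42CN(C)C1)CC3 | target

Total step count: 21. Longest linear sequence: 21 steps (from 1).

Steps most likely to fail

Step 21 (Proposed new method). The prototropic shift that feeds the cyclopentadiene tautomer may be too slow. The iminium ion may instead be captured at C12 or C16, giving seven-membered rings, or be lost to aminal oligomers. The final conjugation into the C12=C13–C14=C15 dienoate may also stall. The fallback uses known chemistry and sets out from 35, isolated as its trifluoroacetate after the aqueous TFA treatment of 34. Condensation with aqueous formaldehyde and 1H-benzotriazole in EtOH should give the N-(benzotriazol-1-ylmethyl)-N-methylamine F1. DBU in MeCN at 60 °C then forms the ester-stabilised cyclopentadienide of ring A, which displaces benzotriazolide at C17 in a benzotriazole-mediated aminoalkylation of a carbon acid, closing ring D to the cross-conjugated 5,5-disubstituted cyclopentadiene F2 (C13=C14, C15=C16, H on C12). Catalytic TFA in CH2Cl2 (or t-BuOK in t-BuOH) should shift the diene into conjugation, and the route is rejoined at 36.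

Step 19. The 3,3-acyloxy shift of the primary propargylic acetate may be sluggish, alkyne hydration or a 1,2-acyloxy shift may compete, and the gold Lewis acid may erode the ketal. The fallback sets out from 29. A carbonylative Stille coupling (Pd(PPh3)4, LiCl, CO at 1 atm, tributyl(vinyl)stannane, THF, 55 °C) should give the cross-conjugated cycloheptenyl vinyl ketone F3. A classical acid-mediated Nazarov cyclisation (MeSO3H, CH2Cl2, 0 °C to rt, aqueous NaHCO3 work-up) closes ring B with concomitant loss of the Boc group and hydrolysis of the ketal, giving the amino cyclopentenone hemiketal F4. The intramolecular Horner–Wadsworth–Emmons reaction (LiCl, DBU, MeCN) then closes ring A, and the route is rejoined at 35, which is treated with formaldehyde as in the second half of step 21.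

Step 8. The hindered lactamol may supply too little open-chain aldehyde for olefination, and the carbamate nitrogen may re-close onto the new enone by aza-Michael addition. The fallback sets out from 13. Reductive ring-opening of the N-Boc lactam with NaBH4 in EtOH should give the N-Boc amino alcohol F5. Dess–Martin oxidation (CH2Cl2, NaHCO3) gives the neopentyl aldehyde F6, which has no α-hydrogen. The same Horner–Wadsworth–Emmons reaction with 15 (LiCl, i-Pr2NEt, MeCN) then rejoins the route at 16.

Further compounds
F1 | step 21 | N-(benzotriazol-1-ylmethyl)-N-methylamine derived from 35 | CC[C@@]1(O)CC[C@@]2(CO1)[C@@H](CN(C)Cn1nnc3ccccc31)CCC1=C3C(=C(C(=O)OC)CC32)CC1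
F2 | step 21 | cross-conjugated diene isomer of 36 (C13=C14 and C15=C16, H on C12, ring D closed) | CC[C@@]1(O)CC[C@@]2(CO1)[C@@H]1CCC3C4=C(CC3)C(C(=O)OC)=C[C@@]42CN(C)C1
F3 | step 19 | cycloheptenyl vinyl ketone: 29 with C(=O)CH=CH2 on C13 in place of OTf | CC[C@@]1(OC)CC[C@@]2(C(CC(C(=O)OC)P(=O)(OC)OC)C(C(=O)C=C)=CCC[C@@H]2CN(C)C(=O)OC(C)(C)C)CO1
F4 | step 19 | amino cyclopentenone hemiketal: 33 without Boc and with the C3 hemiketal | CC[C@@]1(O)CC[C@@]2(C(CC(C(=O)OC)P(=O)(OC)OC)C3=C(CCC3=O)CC[C@@H]2CNC)CO1
F5 | step 8 | N-Boc amino alcohol from reductive opening of 13 (C5 as CH2OH) | OC[C@@](CC#C[Si](C)(C)C)(CO[Si](C)(C)C(C)(C)C)[C@H](CC/C=C\CC)CNC(=O)OC(C)(C)C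
F6 | step 8 | neopentyl aldehyde from F5 (C5 as CHO) | O=C[C@@](CC#C[Si](C)(C)C)(CO[Si](C)(C)C(C)(C)C)[C@H](CC/C=C\CC)CNC(=O)OC(C)(C)C
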